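Everything rests on reading ring C (the pyranone ring O1–C2–C3–C4–C4a–C8a) as the hydrolysed form of a cyclic silyl enol ether, so that the C3–C4 bond can be made as a C3=C4 double bond by ring-closing olefin metathesis. The feature exploited is the C4 ketone flanked by the unsubstituted C3 methylene and, one atom further, the O1-bearing benzylic stereocentre C2: the precursor is an aryl (S)-1-arylallyl ether whose ortho-acetyl group on ring A is masked as its silyl enol ether. C2 is set beforehand by iridium-catalysed asymmetric allylic etherification; the metathesis closes ring C with loss of ethylene, and fluoride then unmasks the ketone and both phenols.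

Key step: step 7

Assumption: the (Sa,Sc,Sc) enantiomer of the phosphoramidite ligand is taken to deliver the (S)-ether, following the accepted sense of induction of this iridium–phosphoramidite catalyst family; the mirror-image ligand would be used if the first run showed the opposite sense.

Throughout, "geranyl" means (2E)-3,7-dimethylocta-2,6-dien-1-yl.

Step 1
Reactants: 1 methyl (2E)-3-(4-hydroxyphenyl)prop-2-enoate; 2 geranyl bromide
Product: 3 methyl (2E)-3-[4-(geranyloxy)phenyl]prop-2-enoate
Conditions: K2CO3, DMF, 25 °C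
Reagents that add atoms: none
Why: Williamson ether synthesis, in which the phenoxide displaces the primary allylic bromide by SN2 and both (E)-olefins keep their geometry.

Step 2
Reactants: 3 methyl (2E)-3-[4-(geranyloxy)phenyl]prop-2-enoate
Product: 4 (2E)-3-[4-(geranyloxy)phenyl]prop-2-en-1-ol
Conditions: i-Bu2AlH (2.5 equiv), CH2Cl2, −78 to 0 °C; aq. potassium sodium tartrate
Reagents that add atoms: none
Why: 1,2-reduction of the α,β-unsaturated ester by i-Bu2AlH should give the allylic alcohol and leave the olefins and the geranyl ether untouched.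

Step 3
Reactants: 4 (2E)-3-[4-(geranyloxy)phenyl]prop-2-en-1-ol
Product: 5 (2E)-3-[4-(geranyloxy)phenyl]prop-2-en-1-yl methyl carbonate
Conditions: ClCO2Me, pyridine, CH2Cl2, 0 °C
Reagents that add atoms: methyl chloroformate, COC(=O)Cl
Why: O-acylation of the primary allylic alcohol installs the carbonate leaving group needed for the allylic substitution.

Step 4
Reactants: 6 1-(2,4,6-trihydroxyphenyl)ethanone
Product: 7 1-[2-hydroxy-4,6-bis(triisopropylsilyloxy)phenyl]ethanone
Conditions: i-Pr3SiCl (2.1 equiv), imidazole, DMF, 0 to 25 °C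
Reagents that add atoms: triisopropylsilyl chloride, CC(C)[Si](Cl)(C(C)C)C(C)C
Why: Phenol silylation should take the para hydroxyl and one ortho hydroxyl, while the last ortho hydroxyl, hydrogen-bonded to the acetyl group and hindered, stays free as the future O1.

Step 5
Reactants: 7 1-[2-hydroxy-4,6-bis(triisopropylsilyloxy)phenyl]ethanone; 5 (2E)-3-[4-(geranyloxy)phenyl]prop-2-en-1-yl methyl carbonate
Product: 9 1-[2-{[(1S)-1-[4-(geranyloxy)phenyl]prop-2-en-1-yl]oxy}-4,6-bis(triisopropylsilyloxy)phenyl]ethanone, via lithium aryloxide 8 (not isolated)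
Conditions: LiN(SiMe3)2 (1.0 equiv), THF, 0 °C; then 5, [Ir(cod)Cl]2 (2 mol %), (Sa,Sc,Sc)-binaphthol-derived N,N-bis(1-phenylethyl)phosphoramidite (4 mol %), THF, 25–50 °C, stopped at full conversion
Reagents that add atoms: none
Why: Iridium-catalysed asymmetric allylic substitution (Tsuji–Trost type), in which the carbonate ionises to a π-allyliridium complex, the aryloxide attacks its aryl-substituted terminus to give the branched ether, and the chiral phosphoramidite selects the face so that C2 is set as (S).

Step 6
Reactants: 9 1-[2-{[(1S)-1-[4-(geranyloxy)phenyl]prop-2-en-1-yl]oxy}-4,6-bis(triisopropylsilyloxy)phenyl]ethanone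
Product: 11 tert-butyldimethylsilyl enol ether of 9 (1-silyloxyethenyl group on ring A), via potassium enolate 10 (not isolated)
Conditions: KN(SiMe3)2 (1.1 equiv), THF, −78 °C; then t-BuMe2SiOTf, −78 to −40 °C; aq. NaHCO3
Reagents that add atoms: tert-butyldimethylsilyl trifluoromethanesulfonate, CC(C)(C)[Si](C)(C)OS(=O)(=O)C(F)(F)F
Why: Kinetic deprotonation of the methyl ketone, the only enolisable position, followed by O-silylation of the hindered enolate should give the silyl enol ether without touching C2.

Step 7
Reactants: 11 tert-butyldimethylsilyl enol ether of 9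
Product: 12 (2S)-4-(tert-butyldimethylsilyloxy)-2-[4-(geranyloxy)phenyl]-5,7-bis(triisopropylsilyloxy)-2H-chromene
Conditions: second-generation Grubbs catalyst RuCl2(=CHPh)(H2IMes)(PCy3) (10 mol %), toluene (0.005 M), 60 °C, argon sparge, dark
Reagents that add atoms: none
Why: The ruthenium alkylidene loads onto the only monosubstituted olefin (the vinyl group at C3), adds intramolecularly by [2+2] cycloaddition to the 1,1-disubstituted silyl enol ether so that C3 bonds to C4, and cycloreversion of the ruthenacyclobutane releases the C3=C4 enol ether and a methylidene that leaves as ethylene. The closest known reaction type is ring-closing olefin metathesis of silyl enol ethers to cyclic silyl enol ethers, together with the metathesis route from 2-vinylphenyl allyl ethers to 2H-chromenes. Ring C is closed as a six-membered 2H-pyran by metathesis across C3 and C4, the chain C3–C2–O1–C8a–C4a–C4 being already in place. No stereocentre is formed; C2 is not touched and should keep its (S) configuration if light and higher temperatures are avoided, since 2H-chromenes can open reversibly by electrocyclic ring opening. The step needs chemoselectivity among four olefins: the two geranyl olefins are trisubstituted and sit para on ring B, so they cannot reach the alkylidene intramolecularly without forming a strained paracyclophane, and high dilution disfavours cross-metathesis.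

Step 8
Reactants: 12 (2S)-4-(tert-butyldimethylsilyloxy)-2-[4-(geranyloxy)phenyl]-5,7-bis(triisopropylsilyloxy)-2H-chromene
Product: 13 (2S)-2-[4-(geranyloxy)phenyl]-5,7-dihydroxy-2,3-dihydro-4H-chromen-4-one (target)
Conditions: Bu4NF (3.5 equiv), AcOH (3.5 equiv), THF, 0 °C
Reagents that add atoms: none
Why: Fluoride cleaves the Si–O bonds of the enol ether and of both aryl silyl ethers, and acetic acid protonates the enol(ate) at C3 before ring C can open, so the ketone should form by tautomerisation with C2 unchanged.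

Compound list
1 | methyl (2E)-3-(4-hydroxyphenyl)prop-2-enoate | COC(=O)/C=C/c1ccc(O)cc1 | starting material
2 | geranyl bromide, (2E)-1-bromo-3,7-dimethylocta-2,6-diene | CC(C)=CCC/C(C)=C/CBr | starting material
3 | methyl (2E)-3-[4-(geranyloxy)phenyl]prop-2-enoate | CC(C)=CCC/C(C)=C/COc1ccc(/C=C/C(=O)OC)cc1 | intermediate
4 | (2E)-3-[4-(geranyloxy)phenyl]prop-2-en-1-ol | CC(C)=CCC/C(C)=C/COc1ccc(/C=C/CO)cc1 | intermediate
5 | (2E)-3-[4-(geranyloxy)phenyl]prop-2-en-1-yl methyl carbonate | CC(C)=CCC/C(C)=C/COc1ccc(/C=C/COC(=O)OC)cc1 | intermediate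
6 | 1-(2,4,6-trihydroxyphenyl)ethanone | CC(=O)c1c(O)cc(O)cc1O | starting material
7 | 1-[2-hydroxy-4,6-bis(triisopropylsilyloxy)phenyl]ethanone | CC(=O)c1c(O)cc(O[Si](C(C)C)(C(C)C)C(C)C)cc1O[Si](C(C)C)(C(C)C)C(C)C | intermediate
8 | lithium 2-acetyl-3,5-bis(triisopropylsilyloxy)phenoxide | CC(=O)c1c([O-])cc(O[Si](C(C)C)(C(C)C)C(C)C)cc1O[Si](C(C)C)(C(C)C)C(C)C.[Li+] | intermediate
9 | 1-[2-{[(1S)-1-[4-(geranyloxy)phenyl]prop-2-en-1-yl]oxy}-4,6-bis(triisopropylsilyloxy)phenyl]ethanone | CC(C)=CCC/C(C)=C/COc1ccc([C@@H](Oc2cc(O[Si](C(C)C)(C(C)C)C(C)C)cc(O[Si](C(C)C)(C(C)C)C(C)C)c2C(C)=O)C=C)cc1 | intermediate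
10 | potassium enolate of 9 | CC(C)=CCC/C(C)=C/COc1ccc([C@@H](Oc2cc(O[Si](C(C)C)(C(C)C)C(C)C)cc(O[Si](C(C)C)(C(C)C)C(C)C)c2C(=C)[O-])C=C)cc1.[K+] | intermediate
11 | tert-butyldimethylsilyl enol ether of 9 | CC(C)=CCC/C(C)=C/COc1ccc([C@@H](Oc2cc(O[Si](C(C)C)(C(C)C)C(C)C)cc(O[Si](C(C)C)(C(C)C)C(C)C)c2C(=C)O[Si](C)(C)C(C)(C)C)C=C)cc1 | intermediate
12 | (2S)-4-(tert-butyldimethylsilyloxy)-2-[4-(geranyloxy)phenyl]-5,7-bis(triisopropylsilyloxy)-2H-chromene | CC(C)=CCC/C(C)=C/COc1ccc([C@@H]2C=C(O[Si](C)(C)C(C)(C)C)c3c(O[Si](C(C)C)(C(C)C)C(C)C)cc(O[Si](C(C)C)(C(C)C)C(C)C)cc3O2)cc1 | intermediate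
13 | (2S)-2-[4-(geranyloxy)phenyl]-5,7-dihydroxy-2,3-dihydro-4H-chromen-4-one | CC(C)=CCC/C(C)=C/COc1ccc([C@@H]2CC(=O)c3c(O)cc(O)cc3O2)cc1 | target

Total step count: 8
Longest linear sequence: 7 steps (steps 1, 2, 3, 5, 6, 7, 8)

Steps most likely to fail

Step 7. Closure onto the hindered 1,1-disubstituted silyl enol ether may be slow. The catalyst could then decay to ruthenium hydrides that isomerise the allyl ether, or engage the geranyl olefins in cross-metathesis, or C2 could erode through reversible electrocyclic opening of the 2H-chromene. The fallback keeps the same ring closure at C3–C4 but uses a stoichiometric titanium alkylidene and an ester carbonyl, whose olefination is irreversible. It sets out from carbonate 5 and returns at target 13. Commercial methyl 2,4,6-trihydroxybenzoate would be bis-silylated as in step 4 to methyl 2-hydroxy-4,6-bis(triisopropylsilyloxy)benzoate F1. Etherification of F1 with 5 under the conditions of step 5 should give methyl 2-{[(1S)-1-[4-(geranyloxy)phenyl]prop-2-en-1-yl]oxy}-4,6-bis(triisopropylsilyloxy)benzoate F2. The reduced titanium ethylidene reagent (TiCl4, Zn, PbCl2 cat., TMEDA, CH3CHBr2, THF) would exchange onto the vinyl group and olefinate the ester carbonyl intramolecularly, giving (2S)-2-[4-(geranyloxy)phenyl]-4-methoxy-5,7-bis(triisopropylsilyloxy)-2H-chromene F3. Aqueous HF in MeCN at 0 °C should then hydrolyse the methyl enol ether and remove both silyl groups to give 13.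

Step 5. The chelated ortho-acyl aryloxide may be too weak a nucleophile, and the electron-rich branched ether may re-ionise on the catalyst, which would erode the enantiomeric purity and leak material to the linear ether. The fallback sets C2 by SN2 inversion instead; it sets out from geranyl bromide 2 and phenol 7 and returns at ether 9. Commercial 4-hydroxybenzaldehyde would be alkylated with 2 (K2CO3, DMF) to 4-(geranyloxy)benzaldehyde F4. Vinylmagnesium bromide should give racemic 1-[4-(geranyloxy)phenyl]prop-2-en-1-ol F5. Kinetic resolution with Candida antarctica lipase B and vinyl acetate is expected, by the usual empirical rule for this enzyme, to acylate the (R)-enantiomer to (1R)-1-[4-(geranyloxy)phenyl]prop-2-en-1-yl acetate F6. Methanolysis (K2CO3, MeOH) would give (1R)-1-[4-(geranyloxy)phenyl]prop-2-en-1-ol F7. Mitsunobu etherification of 7 with F7 (PPh3, DIAD, toluene, −20 °C) should then give 9 with inversion.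

Step 8. A transient C4 enolate formed on fluoride attack at the enol silyl group may open ring C by β-elimination of the O1 phenoxide before it is protonated, which would epimerise C2 on reclosure. The fallback separates the two unmasking events so that no enolate is formed at any time; it sets out from 12 and returns at 13. Acid-catalysed hydrolysis of the silyl enol ether alone (oxalic acid, wet THF, 0 °C, protonation at C3) should give (2S)-2-[4-(geranyloxy)phenyl]-5,7-bis(triisopropylsilyloxy)-2,3-dihydro-4H-chromen-4-one F8. The aryl silyl ethers would then be removed under acidic fluoride conditions (Et3N·3HF, THF, 25 °C) to give 13.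

Further compounds
F1 | step 7 | methyl 2-hydroxy-4,6-bis(triisopropylsilyloxy)benzoate | COC(=O)c1c(O)cc(O[Si](C(C)C)(C(C)C)C(C)C)cc1O[Si](C(C)C)(C(C)C)C(C)C
F2 | step 7 | methyl 2-{[(1S)-1-[4-(geranyloxy)phenyl]prop-2-en-1-yl]oxy}-4,6-bis(triisopropylsilyloxy)benzoate | CC(C)=CCC/C(C)=C/COc1ccc([C@@H](Oc2cc(O[Si](C(C)C)(C(C)C)C(C)C)cc(O[Si](C(C)C)(C(C)C)C(C)C)c2C(=O)OC)C=C)cc1
F3 | step 7 | (2S)-2-[4-(geranyloxy)phenyl]-4-methoxy-5,7-bis(triisopropylsilyloxy)-2H-chromene | CC(C)=CCC/C(C)=C/COc1ccc([C@@H]2C=C(OC)c3c(O[Si](C(C)C)(C(C)C)C(C)C)cc(O[Si](C(C)C)(C(C)C)C(C)C)cc3O2)cc1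
F4 | step 5 | 4-(geranyloxy)benzaldehyde | CC(C)=CCC/C(C)=C/COc1ccc(C=O)cc1
F5 | step 5 | racemic 1-[4-(geranyloxy)phenyl]prop-2-en-1-ol | CC(C)=CCC/C(C)=C/COc1ccc(C(O)C=C)cc1
F6 | step 5 | (1R)-1-[4-(geranyloxy)phenyl]prop-2-en-1-yl acetate | CC(C)=CCC/C(C)=C/COc1ccc([C@H](OC(C)=O)C=C)cc1
F7 | step 5 | (1R)-1-[4-(geranyloxy)phenyl]prop-2-en-1-ol | CC(C)=CCC/C(C)=C/COc1ccc([C@H](O)C=C)cc1
F8 | step 8 | (2S)-2-[4-(geranyloxy)phenyl]-5,7-bis(triisopropylsilyloxy)-2,3-dihydro-4H-chromen-4-one | CC(C)=CCC/C(C)=C/COc1ccc([C@@H]2CC(=O)c3c(O[Si](C(C)C)(C(C)C)C(C)C)cc(O[Si](C(C)C)(C(C)C)C(C)C)cc3O2)cc1
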